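Numbering used throughout: C1 is the lactone carbonyl, C13 the carbinol carbon on the ring oxygen, C8a the methyl carbon on C8.

## Structural features

The target is a single 14-membered lactone (C1 carbonyl to C13, closed through O13) with methyl groups on C2, C4, C6, C8, C10, C12 and C13, hydroxyl groups on C3, C5 and C11, and a ketone at C9. Its ten stereocentres form a contiguous pentad C2–C6 (2,3-syn, 3,4-syn, 4,5-syn, 5,6-anti in the zigzag chain) and a contiguous tetrad C10–C13 (10,11-syn, 11,12-anti, 12,13-syn), separated by the C7 methylene and the lone C8 centre. C2 and C10 have the same configuration and the same neighbours (a carbonyl carbon on one side, an oxygenated carbon on the other), so one chiral dipropionate unit can serve both halves. The fragile parts are the β-hydroxy ketone C9–C11 (retro-aldol, elimination, epimerisation at C8 or C10 under base), the β-hydroxy lactone C1–C3, and the 5-hydroxy/9-ketone pair, which can close to a hemiketal; strong base is excluded once C9 is a ketone and the last step must be mild. The difficulty is twofold: ten stereocentres must be set, and a 14-membered ring must be closed from a chain whose syn-3,5-dioxygen pattern has to lie parallel, as it does in the ring. The key step uses the fact that C8 bears only a methyl group and sits next to the C9 ketone: C8–C9 can be made by adding a C8 alkenyl metal (C8a as a methylene) to a C9 aldehyde, since the C9 carbinol is later oxidised and C8 is created afterwards inside the ring.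

## Logic of the disconnections

33 is traced to 32 by cutting only O–protecting-group bonds: O3 and O5 share an isopropylidene acetal and O11 carries one silyl group. The forward step must be acidic and not basic, so that the C9–C11 aldol unit survives.

32 is traced to 30 by removing the C8–H and C8a–H bonds, and 30 to 29 by lowering C9 to a carbinol. This takes away the C8 stereocentre and makes the C9 configuration irrelevant. In the forward direction the hydride goes to C8a, which is not stereogenic; C8 is set when enolate 31 is protonated, so that protonation, not the hydride delivery, must be face-selective.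

29 is traced to 26 by cutting C8–C9. The cut lies far from the lactone, falls between a methylene-bearing sp2 carbon and a carbonyl carbon, and opens the ring to an ester chain of two similar halves. The forward step must favour ring closure over intermolecular coupling and must touch only the aldehyde. Two bulky silyl ethers on the syn-3,5-diol would resist the parallel O3/O5 arrangement of the ring, so 26 carries a 3,5-acetonide that fixes C2–C6 in the extended form, and only one silyl ether (O11).

26 is traced to 24, in which C9 is an N-methoxy-N-methylamide, and 24 is cut at the C1–O13 ester bond into 15 and 22. This gives a C1–C8 acid with five stereocentres and a C9–C13 alcohol with four. The forward steps must acylate a hindered secondary hydroxyl without epimerising C2, and then reduce the amide but not the ester.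

22 is traced through 21 to 20, a six-membered lactone in which O13 is tied to C9. With O13 masked in the ring, O11 is the only hydroxyl present when the silyl group is put on, and opening the lactone with the amine frees O13–H and sets C9 at the right oxidation level in one step. 20 comes from 19 by acyl transfer that also releases the auxiliary.

19 is traced to 18 by removing the C11–H bond (a 1,3-anti reduction directed by O13), and 18 is cut at C12–C13 into 5 and 16. The forward aldol must give the 10,12-anti, 12,13-syn pattern.

15 is traced through 14 and 13 to 12 by cutting the C1–O bond, the acetal and the C3–H bond (a 1,3-syn reduction), and 12 is cut at C4–C5 into 5 and 10. The forward aldol must give the 2,4-syn, 4,5-syn, 5,6-anti pattern; enolate control and the aldehyde's own preference should reinforce each other.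

10 is traced through 9 to 8, and 8 is cut at C6–C7 into 1 and 6. The alkylation sets C6 and brings in C7, C8, C8a and the bromine in one step.

5 is traced through 4 to 1 and 2 (C–C bond of a syn aldol, then oxidation). One auxiliary enantiomer, 1, therefore supplies C2, C6 and C10.

## Other disconnections considered

Alternative 1: The cut removes the C5–O, C6–H, C8–H and C9–O bonds of a C3–C11 segment and leads back to the (E,E)-skipped diene A2. In the forward key step thexylborane (from BH3 and 2,3-dimethylbut-2-ene) would add to one trisubstituted alkene, the monoalkylborane would add to the second through a six-membered borinane, and NaOH/H2O2 would give the 5,9-diol A1.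
- In favour: four stereocentres (C5, C6, C8, C9) would come from two alkene geometries in one operation. C8 would be fixed in the open chain relative to C6 by the chair borinane; on certainty at C8 this is better than the chosen plan, which relies on a protonation inside the macrocycle.
- Against: A1 ends in CH2O groups at C3 and C11, so C2, C3, C11, C12 and C13 would still need two stereoselective chain extensions, and the ring would be closed by a separate lactonisation. The face selectivity at each alkene would rest only on allylic strain from C4 and C10. The two halves of A1 are mirror images apart from their end groups, so the 5- and 9-hydroxyls, which must end as carbinol and ketone, would be hard to tell apart.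
- Comparison: both plans pass through a disposable C9 carbinol, and are equal on that point. The key step of A2 to A1 forms no ring and no skeletal C–C bond, so the total would be expected to exceed the 20 steps of the chosen plan.

Alternative 2: The cut is C2–C3 and leads back to the O13 propionate A4, which carries a β-lactone across C3–C5. In the forward key step LiN(SiMe3)2 would form the lithium ester enolate, C2 would attack the β-lactone carbonyl, and acyl–oxygen cleavage would release the C5 alkoxide and close the ring to the 3-oxo-5-hydroxy lactone A3.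
- In favour: the ring closure is a C–C bond formation driven by release of four-ring strain. C8 and every centre from C4 to C13 would be set in the open chain, which is better than the chosen plan for C8. O13 would be acylated with a simple propionyl unit instead of a valuable acid, which is also better.
- Against: the enolate of a secondary alkyl propionate can fragment to a ketene or condense with itself, and the β-lactone has an acidic C4–H that invites enolisation and ring opening by elimination. C2 of A3 lies between two carbonyls and would settle under thermodynamic control, which may or may not favour 2R. The C3 ketone would then need a face-selective reduction inside the ring; this is the same kind of macrocyclic control the chosen plan needs at C8, so the two are equal in kind there. Releasing and oxidising C9 would require protection of O3 and O5 first.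
- Comparison: about five steps would follow the key step, against three in the chosen plan, and the C3–C13 chain with its nine centres would be built linearly instead of from two halves.

Alternative 3: The cut is C11=C12 (then C11–O and C12–H) and leads back to the diene ester A6. In the forward key step the second-generation Hoveyda–Grubbs catalyst would join the C10 vinyl group and the C12 isopropenyl group, with loss of the two terminal methylene carbons as a volatile alkene, to give the (E)-alkene lactone A5. Hydroboration from the ring periphery would follow; syn addition to the E-alkene with boron on C11 would give the 11,12-anti relationship.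
- In favour: the C12–C13 part of A6 is a five-carbon allylic alcohol, so the whole C9–C13 fragment synthesis would be replaced by one esterification, which is better on step count before ring closure. C8 would be set in the open chain (better). The ring closure is catalytic and needs no stoichiometric chromium (better in practice).
- Against: metathesis onto a 1,1-disubstituted alkene next to the acyloxy carbon C13, forming a trisubstituted alkene in a 14-membered ring, would be slow, and its geometry is not assured; the Z-alkene would give the wrong 11,12-relationship. Two stereocentres (C11, C12) would then hang on one face selection in the macrocycle, against one centre (C8) in the chosen plan. The borane must spare the lactone, and O11 would need protection before C9 is unmasked and oxidised.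
- Comparison: about five steps would follow the key step against three; the chosen plan sets C11 and C12 by acyclic reactions with well-understood control.

Key step: step 17

Assumption: 29 is formed and carried on as a mixture of C9 epimers; the (9S) epimer is the one drawn and named.

## Route

Step 1
Reactants: 1 (R)-4-benzyl-3-propionyloxazolidin-2-one; 2 propanal
Product: 4 (R)-4-benzyl-3-[(2R,3S)-3-hydroxy-2-methylpentanoyl]oxazolidin-2-one, via Z-dibutylboron enolate 3 (not isolated)
Conditions: Bu2BOTf, i-Pr2NEt, CH2Cl2, 0 °C; 2, −78 → 0 °C; H2O2, MeOH, pH 7 buffer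
Reagents that add atoms: none
Why: Evans syn aldol reaction: enolate 3 reacts through a Zimmerman–Traxler chair with the auxiliary carbonyl turned away from boron, so the aldehyde takes the enolate face remote from the benzyl group and the 2R,3S syn adduct should form.

Step 2
Reactants: 4 (R)-4-benzyl-3-[(2R,3S)-3-hydroxy-2-methylpentanoyl]oxazolidin-2-one
Product: 5 (R)-4-benzyl-3-[(2R)-2-methyl-3-oxopentanoyl]oxazolidin-2-one
Conditions: SO3·pyridine, DMSO, i-Pr2NEt, CH2Cl2, −10 → 0 °C
Reagents that add atoms: none
Why: Parikh–Doering oxidation: the carbinol is oxidised under mild amine-base conditions, and the C2 hydrogen of the β-ketoimide is held near the imide plane by allylic strain and is poorly aligned for removal, so C2 should keep its configuration.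

Step 3
Reactants: 1 (R)-4-benzyl-3-propionyloxazolidin-2-one; 6 2,3-dibromopropene
Product: 8 (R)-4-benzyl-3-[(2S)-4-bromo-2-methylpent-4-enoyl]oxazolidin-2-one, via sodium Z-enolate 7 (not isolated)
Conditions: NaN(SiMe3)2, THF, −78 °C; 6, −78 → −40 °C
Reagents that add atoms: none
Why: Evans asymmetric alkylation: the chelated enolate 7 is alkylated by the allylic bromide on the face opposite the benzyl group, which sets C6 as S; the vinylic bromide does not undergo substitution.

Step 4
Reactants: 8 (R)-4-benzyl-3-[(2S)-4-bromo-2-methylpent-4-enoyl]oxazolidin-2-one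
Product: 9 (2S)-4-bromo-2-methylpent-4-en-1-ol
Conditions: LiBH4, MeOH (1 equiv), Et2O, 0 °C
Reagents that add atoms: none
Why: Reductive cleavage of an N-acyloxazolidinone: hydride attacks the exocyclic carbonyl, the auxiliary is released for re-use, and the stereocentre and the bromoalkene are not involved.

Step 5
Reactants: 9 (2S)-4-bromo-2-methylpent-4-en-1-ol
Product: 10 (2S)-4-bromo-2-methylpent-4-enal
Conditions: Dess–Martin periodinane, NaHCO3, CH2Cl2, 0 °C → rt
Reagents that add atoms: none
Why: Dess–Martin oxidation: the buffered, base-free medium should leave the α-stereocentre intact; the volatile, epimerisable aldehyde is used at once without chromatography.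

Step 6
Reactants: 5 (R)-4-benzyl-3-[(2R)-2-methyl-3-oxopentanoyl]oxazolidin-2-one; 10 (2S)-4-bromo-2-methylpent-4-enal
Product: 12 (R)-4-benzyl-3-[(2R,4R,5S,6S)-8-bromo-5-hydroxy-2,4,6-trimethyl-3-oxonon-8-enoyl]oxazolidin-2-one, via trichlorotitanium Z-enolate 11 (not isolated)
Conditions: TiCl4, i-Pr2NEt, CH2Cl2, −10 °C; 10, −78 °C
Reagents that add atoms: none
Why: Titanium-mediated syn aldol reaction of a β-ketoimide: the C2 stereocentre of 11 steers the aldehyde to the 2,4-syn, 4,5-syn product, and the anti-Felkin preference of Z-enolates toward α-methyl aldehydes points the same way (matched case), which should set C4 as R and C5 as S.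

Step 7
Reactants: 12 (R)-4-benzyl-3-[(2R,4R,5S,6S)-8-bromo-5-hydroxy-2,4,6-trimethyl-3-oxonon-8-enoyl]oxazolidin-2-one
Product: 13 (R)-4-benzyl-3-[(2R,3S,4R,5S,6S)-8-bromo-3,5-dihydroxy-2,4,6-trimethylnon-8-enoyl]oxazolidin-2-one
Conditions: Zn(BH4)2, CH2Cl2/Et2O, −20 °C
Reagents that add atoms: none
Why: Chelation-controlled 1,3-syn reduction: zinc ties the C5 hydroxyl to the C3 ketone and external hydride enters the chelate from its open face, which should give the 3S carbinol syn to O5; the imide carbonyls are not reduced at this temperature.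

Step 8
Reactants: 13 (R)-4-benzyl-3-[(2R,3S,4R,5S,6S)-8-bromo-3,5-dihydroxy-2,4,6-trimethylnon-8-enoyl]oxazolidin-2-one
Product: 14 (R)-4-benzyl-3-{(2R)-2-[(4S,5R,6S)-6-[(2S)-4-bromopent-4-en-2-yl]-2,2,5-trimethyl-1,3-dioxan-4-yl]propanoyl}oxazolidin-2-one
Conditions: 2,2-dimethoxypropane, CSA (cat.), CH2Cl2, rt
Reagents that add atoms: 2,2-dimethoxypropane, COC(C)(C)OC
Why: Acid-catalysed transacetalisation: the syn-1,3-diol closes to a chair 1,3-dioxane with the C2 and C6 chains equatorial; no stereocentre is touched and the free δ-hydroxyl can no longer attack the imide.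

Step 9
Reactants: 14 (R)-4-benzyl-3-{(2R)-2-[(4S,5R,6S)-6-[(2S)-4-bromopent-4-en-2-yl]-2,2,5-trimethyl-1,3-dioxan-4-yl]propanoyl}oxazolidin-2-one
Product: 15 (2R)-2-[(4S,5R,6S)-6-[(2S)-4-bromopent-4-en-2-yl]-2,2,5-trimethyl-1,3-dioxan-4-yl]propanoic acid
Conditions: LiOH, H2O2, THF/H2O, 0 °C; Na2SO3; dilute HCl to pH 4, 0 °C
Reagents that add atoms: hydrogen peroxide, OO
Why: Hydroperoxide cleavage of an N-acyloxazolidinone: the small, weakly basic hydroperoxide anion attacks the exocyclic carbonyl and the sulfite quench removes peroxide; C2 is not enolised and the acetal and bromoalkene are inert.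

Step 10
Reactants: 5 (R)-4-benzyl-3-[(2R)-2-methyl-3-oxopentanoyl]oxazolidin-2-one; 16 acetaldehyde
Product: 18 (R)-4-benzyl-3-[(2R,4S,5R)-5-hydroxy-2,4-dimethyl-3-oxohexanoyl]oxazolidin-2-one, via tin triflate Z-enolate 17 (not isolated)
Conditions: Sn(OTf)2, Et3N, CH2Cl2, −20 °C; 16, −78 °C
Reagents that add atoms: none
Why: Divalent-tin-mediated syn aldol reaction of a β-ketoimide: enolate 17 reacts on the enolate face opposite to that used by the titanium enolate, which should give the 2,4-anti, 4,5-syn adduct and so set the future C12 and C13.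

Step 11
Reactants: 18 (R)-4-benzyl-3-[(2R,4S,5R)-5-hydroxy-2,4-dimethyl-3-oxohexanoyl]oxazolidin-2-one
Product: 19 (R)-4-benzyl-3-[(2R,3S,4S,5R)-3,5-dihydroxy-2,4-dimethylhexanoyl]oxazolidin-2-one
Conditions: Me4NBH(OAc)3, MeCN/AcOH, −30 → −20 °C
Reagents that add atoms: none
Why: Hydroxyl-directed 1,3-anti reduction (Evans–Saksena): the C13 hydroxyl exchanges onto boron and hydride is delivered internally through a chair transition state, which should give the C11 carbinol anti to O13.

Step 12
Reactants: 19 (R)-4-benzyl-3-[(2R,3S,4S,5R)-3,5-dihydroxy-2,4-dimethylhexanoyl]oxazolidin-2-one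
Product: 20 (3R,4S,5R,6R)-4-hydroxy-3,5,6-trimethyloxan-2-one
Conditions: DBU (cat.), CH2Cl2, 0 °C → rt
Reagents that add atoms: none
Why: Intramolecular acyl transfer (lactonisation): the C13 hydroxyl attacks the activated exocyclic imide carbonyl through a six-membered transition state and expels the auxiliary, while the C11 hydroxyl could only form a four-membered ring and stays free, so the two hydroxyls are told apart.

Step 13
Reactants: 20 (3R,4S,5R,6R)-4-hydroxy-3,5,6-trimethyloxan-2-one
Product: 21 (3R,4S,5S,6R)-4-[(tert-butyldimethylsilyl)oxy]-3,5,6-trimethyloxan-2-one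
Conditions: TBSOTf, 2,6-lutidine, CH2Cl2, −78 → 0 °C
Reagents that add atoms: tert-butyldimethylsilyl triflate, CC(C)(C)[Si](C)(C)OS(=O)(=O)C(F)(F)F
Why: Silylation with a silyl triflate: the only hydroxyl of 20 is flanked by two methyl-bearing carbons and needs the triflate; 2,6-lutidine is too weak a base to enolise the lactone.

Step 14
Reactants: 21 (3R,4S,5S,6R)-4-[(tert-butyldimethylsilyl)oxy]-3,5,6-trimethyloxan-2-one
Product: 22 (2R,3S,4S,5R)-3-[(tert-butyldimethylsilyl)oxy]-5-hydroxy-N-methoxy-N,2,4-trimethylhexanamide
Conditions: MeNHOMe·HCl, Me3Al, CH2Cl2, 0 °C → rt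
Reagents that add atoms: N,O-dimethylhydroxylamine hydrochloride, CNOC.Cl
Why: Weinreb amidation of a lactone: the aluminium amide made from Me3Al and the amine hydrochloride opens the lactone at the acyl carbon, freeing O13–H and leaving C9 as a latent aldehyde; the medium is Lewis acidic and not basic, so C10 and the silyl ether should hold, and 22 is used promptly to avoid reclosure.

Step 15
Reactants: 15 (2R)-2-[(4S,5R,6S)-6-[(2S)-4-bromopent-4-en-2-yl]-2,2,5-trimethyl-1,3-dioxan-4-yl]propanoic acid; 22 (2R,3S,4S,5R)-3-[(tert-butyldimethylsilyl)oxy]-5-hydroxy-N-methoxy-N,2,4-trimethylhexanamide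
Product: 24 (2R,3S,4S,5R)-4-[(tert-butyldimethylsilyl)oxy]-6-[methoxy(methyl)amino]-3,5-dimethyl-6-oxohexan-2-yl ester of 15, via mixed anhydride 23 (not isolated)
Conditions: 2,4,6-Cl3C6H2COCl, Et3N, THF, rt; 22, DMAP, toluene, rt
Reagents that add atoms: none
Why: Yamaguchi esterification: the acid is activated as 23 and DMAP passes the acyl group to the C13 hydroxyl; the hindered aroyl carbonyl of 23 is not attacked, and short contact with base limits ketene formation and loss of configuration at C2.

Step 16
Reactants: 24 (2R,3S,4S,5R)-4-[(tert-butyldimethylsilyl)oxy]-6-[methoxy(methyl)amino]-3,5-dimethyl-6-oxohexan-2-yl ester of 15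
Product: 26 (2R,3S,4S,5R)-4-[(tert-butyldimethylsilyl)oxy]-3,5-dimethyl-6-oxohexan-2-yl ester of 15, via aluminium hemiaminal 25 (not isolated)
Conditions: i-Bu2AlH (small excess), THF, −78 °C; aq. potassium sodium tartrate
Reagents that add atoms: none
Why: Partial reduction of an N-methoxy-N-methylamide: hydride adds to the amide carbonyl and the chelated adduct 25 persists at −78 °C, releasing the aldehyde only on work-up; the α-branched ester of a hindered secondary alcohol should react more slowly with a small excess of reagent, and 26 is used without delay to protect C10.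

Step 17
Reactants: 26 (2R,3S,4S,5R)-4-[(tert-butyldimethylsilyl)oxy]-3,5-dimethyl-6-oxohexan-2-yl ester of 15
Product: 29 11-O-(tert-butyldimethylsilyl)-3,5-O-isopropylidene-9-dihydro-8,8a-didehydro-8,8a-deoxyoleandolide (9-hydroxy-8-methylene 14-membered lactone, C9 epimers, 9S drawn), via alkenylchromium dichloride 27 (not isolated), via chromium alkoxide 28 (not isolated)
Conditions: CrCl2 (excess), NiCl2 (cat.), DMSO/THF, rt, slow addition of 26 to about 2 mM; aqueous work-up
Reagents that add atoms: none
Why: Nozaki–Hiyama–Kishi reaction used as a macrocyclisation, a known reaction type for haloalkene aldehydes. CrCl2 reduces NiCl2 to zerovalent nickel, which inserts into the C8–Br bond; the alkenyl group then passes to trivalent chromium to give 27, and divalent chromium returns nickel to the cycle. 27 adds through C8 to the C9 aldehyde to give alkoxide 28, which is hydrolysed on work-up to 29; the new C8–C9 bond closes the 14-membered ring in a 14-exo-trig mode, the carbonyl oxygen ending outside the ring. The new C9 stereocentre is controlled only weakly, by Felkin–Anh bias from C10 and by the geometry of ring closure, and no control is needed because step 18 removes it. The step needs cyclisation to outrun intermolecular coupling: slow addition keeps 26 dilute, the slow oxidative addition into the alkenyl bromide keeps 27 scarcer still, and the 3,5-dioxane holds C2–C6 in the extended shape the ring requires. It also needs chemoselectivity, which the reagent supplies: alkenylchromium species add to aldehydes but not to esters, acetals or silyl ethers, and they are too weakly basic to enolise the aldehyde, so C10 should keep its configuration.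

Step 18
Reactants: 29 11-O-(tert-butyldimethylsilyl)-3,5-O-isopropylidene-9-dihydro-8,8a-didehydro-8,8a-deoxyoleandolide (both C9 epimers)
Product: 30 11-O-(tert-butyldimethylsilyl)-3,5-O-isopropylidene-8,8a-didehydro-8,8a-deoxyoleandolide (8-methylene 9-ketone)
Conditions: Dess–Martin periodinane, NaHCO3, CH2Cl2, rt
Reagents that add atoms: none
Why: Dess–Martin oxidation of an allylic alcohol: both C9 epimers converge on one enone; the buffered, neutral medium spares the acetal and the silyl ether and should not move the exocyclic double bond into the ring.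

Step 19
Reactants: 30 11-O-(tert-butyldimethylsilyl)-3,5-O-isopropylidene-8,8a-didehydro-8,8a-deoxyoleandolide
Product: 32 11-O-(tert-butyldimethylsilyl)-3,5-O-isopropylidene-8,8a-deoxyoleandolide, via copper enolate 31 (not isolated)
Conditions: [(Ph3P)CuH]6, H2O, toluene, rt
Reagents that add atoms: none
Why: Copper hydride conjugate reduction: hydride adds to the unhindered exocyclic C8a, which is not a stereocentre, and enolate 31 is then protonated at C8 by water; C8 is created in this protonation, which is expected to occur on the outer face of the ring (macrocyclic control) and give 8R; esters, acetals and silyl ethers are inert and no free base is present.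

Step 20
Reactants: 32 11-O-(tert-butyldimethylsilyl)-3,5-O-isopropylidene-8,8a-deoxyoleandolide
Product: 33 8,8a-deoxyoleandolide
Conditions: HF (48% aq.), MeCN, 0 °C → rt
Reagents that add atoms: none
Why: Acidic fluoride deprotection: aqueous HF hydrolyses the isopropylidene acetal and cleaves the Si–O bond in one operation; the medium is acidic and not basic, so the β-hydroxy ketone and the lactone are not exposed to retro-aldol cleavage or elimination.

## Compound list

1 | (R)-4-benzyl-3-propionyloxazolidin-2-one | CCC(=O)N1[C@H](Cc2ccccc2)COC1=O | starting material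
2 | propanal | CCC=O | starting material
3 | Z-dibutylboron enolate of 1 (formed in the flask) | C/C=C(\OB(CCCC)CCCC)N1[C@H](Cc2ccccc2)COC1=O | intermediate
4 | (R)-4-benzyl-3-[(2R,3S)-3-hydroxy-2-methylpentanoyl]oxazolidin-2-one | CC[C@H](O)[C@@H](C)C(=O)N1[C@H](Cc2ccccc2)COC1=O | intermediate
5 | (R)-4-benzyl-3-[(2R)-2-methyl-3-oxopentanoyl]oxazolidin-2-one | CCC(=O)[C@@H](C)C(=O)N1[C@H](Cc2ccccc2)COC1=O | intermediate
6 | 2,3-dibromopropene | BrCC(Br)=C | starting material
7 | sodium Z-enolate of 1 (formed in the flask) | C/C=C(\O[Na])N1[C@H](Cc2ccccc2)COC1=O | intermediate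
8 | (R)-4-benzyl-3-[(2S)-4-bromo-2-methylpent-4-enoyl]oxazolidin-2-one | C=C(Br)C[C@H](C)C(=O)N1[C@H](Cc2ccccc2)COC1=O | intermediate
9 | (2S)-4-bromo-2-methylpent-4-en-1-ol | C=C(Br)C[C@H](C)CO | intermediate
10 | (2S)-4-bromo-2-methylpent-4-enal | C=C(Br)C[C@H](C)C=O | intermediate
11 | trichlorotitanium Z-enolate of 5, tetravalent titanium, enolised toward the ethyl group (formed in the flask) | C/C=C(\O[Ti](Cl)(Cl)Cl)[C@@H](C)C(=O)N1[C@H](Cc2ccccc2)COC1=O | intermediate
12 | (R)-4-benzyl-3-[(2R,4R,5S,6S)-8-bromo-5-hydroxy-2,4,6-trimethyl-3-oxonon-8-enoyl]oxazolidin-2-one | C=C(Br)C[C@H](C)[C@H](O)[C@@H](C)C(=O)[C@@H](C)C(=O)N1[C@H](Cc2ccccc2)COC1=O | intermediate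
13 | (R)-4-benzyl-3-[(2R,3S,4R,5S,6S)-8-bromo-3,5-dihydroxy-2,4,6-trimethylnon-8-enoyl]oxazolidin-2-one | C=C(Br)C[C@H](C)[C@H](O)[C@@H](C)[C@H](O)[C@@H](C)C(=O)N1[C@H](Cc2ccccc2)COC1=O | intermediate
14 | (R)-4-benzyl-3-{(2R)-2-[(4S,5R,6S)-6-[(2S)-4-bromopent-4-en-2-yl]-2,2,5-trimethyl-1,3-dioxan-4-yl]propanoyl}oxazolidin-2-one | C=C(Br)C[C@H](C)[C@H](OC(C)(C)O1)[C@@H](C)[C@H]1[C@@H](C)C(=O)N2[C@H](Cc3ccccc3)COC2=O | intermediate
15 | (2R)-2-[(4S,5R,6S)-6-[(2S)-4-bromopent-4-en-2-yl]-2,2,5-trimethyl-1,3-dioxan-4-yl]propanoic acid | C=C(Br)C[C@H](C)[C@H](OC(C)(C)O1)[C@@H](C)[C@H]1[C@@H](C)C(=O)O | intermediate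
16 | acetaldehyde | CC=O | starting material
17 | tin triflate Z-enolate of 5, divalent tin, enolised toward the ethyl group (formed in the flask) | C/C=C(\O[Sn]OS(=O)(=O)C(F)(F)F)[C@@H](C)C(=O)N1[C@H](Cc2ccccc2)COC1=O | intermediate
18 | (R)-4-benzyl-3-[(2R,4S,5R)-5-hydroxy-2,4-dimethyl-3-oxohexanoyl]oxazolidin-2-one | O[C@H](C)[C@H](C)C(=O)[C@@H](C)C(=O)N1[C@H](Cc2ccccc2)COC1=O | intermediate
19 | (R)-4-benzyl-3-[(2R,3S,4S,5R)-3,5-dihydroxy-2,4-dimethylhexanoyl]oxazolidin-2-one | O[C@H](C)[C@H](C)[C@H](O)[C@@H](C)C(=O)N1[C@H](Cc2ccccc2)COC1=O | intermediate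
20 | (3R,4S,5R,6R)-4-hydroxy-3,5,6-trimethyloxan-2-one | C[C@H]1OC(=O)[C@H](C)[C@@H](O)[C@H]1C | intermediate
21 | (3R,4S,5S,6R)-4-[(tert-butyldimethylsilyl)oxy]-3,5,6-trimethyloxan-2-one | C[C@H]1OC(=O)[C@H](C)[C@@H](O[Si](C)(C)C(C)(C)C)[C@H]1C | intermediate
22 | (2R,3S,4S,5R)-3-[(tert-butyldimethylsilyl)oxy]-5-hydroxy-N-methoxy-N,2,4-trimethylhexanamide | O[C@H](C)[C@H](C)[C@H](O[Si](C)(C)C(C)(C)C)[C@@H](C)C(=O)N(C)OC | intermediate
23 | mixed anhydride of 15 with 2,4,6-trichlorobenzoic acid (formed in the flask) | C=C(Br)C[C@H](C)[C@H](OC(C)(C)O1)[C@@H](C)[C@H]1[C@@H](C)C(=O)OC(=O)c2c(Cl)cc(Cl)cc2Cl | intermediate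
24 | (2R,3S,4S,5R)-4-[(tert-butyldimethylsilyl)oxy]-6-[methoxy(methyl)amino]-3,5-dimethyl-6-oxohexan-2-yl (2R)-2-[(4S,5R,6S)-6-[(2S)-4-bromopent-4-en-2-yl]-2,2,5-trimethyl-1,3-dioxan-4-yl]propanoate | C=C(Br)C[C@H](C)[C@H](OC(C)(C)O1)[C@@H](C)[C@H]1[C@@H](C)C(=O)O[C@H](C)[C@H](C)[C@H](O[Si](C)(C)C(C)(C)C)[C@@H](C)C(=O)N(C)OC | intermediate
25 | diisobutylaluminium hemiaminal of 24 at C9, configuration at C9 not assigned (formed in the flask) | C=C(Br)C[C@H](C)[C@H](OC(C)(C)O1)[C@@H](C)[C@H]1[C@@H](C)C(=O)O[C@H](C)[C@H](C)[C@H](O[Si](C)(C)C(C)(C)C)[C@@H](C)C(O[Al](CC(C)C)CC(C)C)N(C)OC | intermediate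
26 | (2R,3S,4S,5R)-4-[(tert-butyldimethylsilyl)oxy]-3,5-dimethyl-6-oxohexan-2-yl (2R)-2-[(4S,5R,6S)-6-[(2S)-4-bromopent-4-en-2-yl]-2,2,5-trimethyl-1,3-dioxan-4-yl]propanoate (C9 aldehyde, C8 2-bromoalkene) | C=C(Br)C[C@H](C)[C@H](OC(C)(C)O1)[C@@H](C)[C@H]1[C@@H](C)C(=O)O[C@H](C)[C@H](C)[C@H](O[Si](C)(C)C(C)(C)C)[C@@H](C)C=O | intermediate
27 | alkenylchromium dichloride from 26, trivalent chromium on C8 (formed in the flask) | C=C([Cr](Cl)Cl)C[C@H](C)[C@H](OC(C)(C)O1)[C@@H](C)[C@H]1[C@@H](C)C(=O)O[C@H](C)[C@H](C)[C@H](O[Si](C)(C)C(C)(C)C)[C@@H](C)C=O | intermediate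
28 | chromium alkoxide of 29, trivalent chromium on O9, 9S drawn (formed in the flask) | O=C1[C@H](C)[C@@H](OC(C)(C)O2)[C@H](C)[C@@H]2[C@@H](C)CC(=C)[C@@H](O[Cr](Cl)Cl)[C@H](C)[C@@H](O[Si](C)(C)C(C)(C)C)[C@@H](C)[C@@H](C)O1 | intermediate
29 | 11-O-(tert-butyldimethylsilyl)-3,5-O-isopropylidene-9-dihydro-8,8a-didehydro-8,8a-deoxyoleandolide (9-hydroxy-8-methylene lactone; C9 epimers, 9S drawn) | O=C1[C@H](C)[C@@H](OC(C)(C)O2)[C@H](C)[C@@H]2[C@@H](C)CC(=C)[C@@H](O)[C@H](C)[C@@H](O[Si](C)(C)C(C)(C)C)[C@@H](C)[C@@H](C)O1 | intermediate
30 | 11-O-(tert-butyldimethylsilyl)-3,5-O-isopropylidene-8,8a-didehydro-8,8a-deoxyoleandolide (8-methylene 9-ketone) | O=C1[C@H](C)[C@@H](OC(C)(C)O2)[C@H](C)[C@@H]2[C@@H](C)CC(=C)C(=O)[C@H](C)[C@@H](O[Si](C)(C)C(C)(C)C)[C@@H](C)[C@@H](C)O1 | intermediate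
31 | C8–C9 copper enolate from 30, monovalent copper, phosphine omitted, double-bond geometry not assigned (formed in the flask) | O=C1[C@H](C)[C@@H](OC(C)(C)O2)[C@H](C)[C@@H]2[C@@H](C)CC(C)=C(O[Cu])[C@H](C)[C@@H](O[Si](C)(C)C(C)(C)C)[C@@H](C)[C@@H](C)O1 | intermediate
32 | 11-O-(tert-butyldimethylsilyl)-3,5-O-isopropylidene-8,8a-deoxyoleandolide, (2R,3S,4R,5S,6S,8R,10R,11S,12S,13R) | O=C1[C@H](C)[C@@H](OC(C)(C)O2)[C@H](C)[C@@H]2[C@@H](C)C[C@@H](C)C(=O)[C@H](C)[C@@H](O[Si](C)(C)C(C)(C)C)[C@@H](C)[C@@H](C)O1 | intermediate
33 | 8,8a-deoxyoleandolide, (3R,4S,5R,6S,7S,9R,11R,12S,13R,14R)-4,6,12-trihydroxy-3,5,7,9,11,13,14-heptamethyloxacyclotetradecane-2,10-dione | C[C@@H]1[C@@H](O)[C@@H](C)C[C@@H](C)C(=O)[C@H](C)[C@@H](O)[C@@H](C)[C@@H](C)OC(=O)[C@H](C)[C@H]1O | target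

## Step count and least certain steps

Total step count: 20. Longest linear sequence: 13 steps from 1 (steps 3–9, then 15–20); the branch through steps 1, 2, 10–14 and 15–20 is equally long.

Step 17 (key step). The most likely failure is intermolecular coupling to dimers and oligomers. Slow oxidative addition of zerovalent nickel into the 2-bromoalkene adds to the risk, because the aldehyde then stays exposed to Lewis-acidic chromium salts, which invites epimerisation at C10 or reductive dimerisation of the aldehyde. The fallback makes C8–C9 between fragments and closes the ring at the ester; it sets out from 22 and 14 and comes back at 29. 22 is silylated at O13 (Et3SiOTf, 2,6-lutidine) to give the 5-triethylsilyl ether of 22, F1, and i-Bu2AlH turns this into the corresponding C9 aldehyde F2. CrCl2 with catalytic NiCl2 in DMSO couples 14 with an excess of F2 at ordinary concentration to give the open-chain C1–C13 allylic alcohol F3 (C9 epimers, auxiliary still on C1). LiOH/H2O2 removes the auxiliary to give the 13-silyloxy acid F4, and buffered HF·pyridine takes off only the triethylsilyl group to give the 9,13-dihydroxy acid F5. Yamaguchi macrolactonisation (2,4,6-trichlorobenzoyl chloride, Et3N, then DMAP, toluene, high dilution) closes O13–C1 and delivers 29; the C9 hydroxyl could only form a 10-membered ring.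

Step 19. The most likely failure is protonation of enolate 31 from the wrong face, giving the C8 epimer; migration of the exocyclic double bond of 30 into the ring before reduction is a second risk. Correcting C8 by base would endanger C10 and invite β-elimination of the 11-silyloxy group.

Step 16. The most likely failure is competing reduction of the C1 ester or over-reduction of the aldehyde; loss of configuration at C10 during work-up and reclosure of 22 to a lactone during step 15 are related risks. The fallback avoids the amide altogether; it sets out from 21 and comes back at 26, bypassing steps 14–16. LiBH4 opens 21 to the 1,5-diol F6; Et3SiCl and imidazole at low temperature silylate the primary hydroxyl to give the primary triethylsilyl ether F7; Yamaguchi esterification of F7 with 15 gives the ester F8; HF·pyridine buffered with pyridine removes the primary triethylsilyl group to give the primary alcohol F9; Dess–Martin oxidation of F9 gives 26.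

Step 12. The most likely failure is attack of an alkoxide on the ring carbonyl of the oxazolidinone (carbamate transfer) in place of the exocyclic carbonyl, or incomplete acyl transfer. The fallback separates cleavage from ring closure; it sets out from 19 and comes back at 20. LiOH/H2O2 cleaves the auxiliary to give the dihydroxy acid F10, which closes through its δ-hydroxyl on warming with catalytic pyridinium p-toluenesulfonate in benzene to give 20.

## Further compounds

F1 | step 17 | (2R,3S,4S,5R)-3-[(tert-butyldimethylsilyl)oxy]-N-methoxy-N,2,4-trimethyl-5-[(triethylsilyl)oxy]hexanamide | CC[Si](CC)(CC)O[C@H](C)[C@H](C)[C@H](O[Si](C)(C)C(C)(C)C)[C@@H](C)C(=O)N(C)OC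
F2 | step 17 | (2R,3S,4S,5R)-3-[(tert-butyldimethylsilyl)oxy]-2,4-dimethyl-5-[(triethylsilyl)oxy]hexanal | CC[Si](CC)(CC)O[C@H](C)[C@H](C)[C@H](O[Si](C)(C)C(C)(C)C)[C@@H](C)C=O
F3 | step 17 | open-chain C1–C13 allylic alcohol: 14 joined at C8 to the carbinol carbon of F2, 8-methylene, C9 epimers | CC[Si](CC)(CC)O[C@H](C)[C@H](C)[C@H](O[Si](C)(C)C(C)(C)C)[C@@H](C)C(O)C(=C)C[C@H](C)[C@H](OC(C)(C)O1)[C@@H](C)[C@H]1[C@@H](C)C(=O)N2[C@H](Cc3ccccc3)COC2=O
F4 | step 17 | C1 carboxylic acid from F3 (13-triethylsilyloxy, 9-hydroxy, 8-methylene) | CC[Si](CC)(CC)O[C@H](C)[C@H](C)[C@H](O[Si](C)(C)C(C)(C)C)[C@@H](C)C(O)C(=C)C[C@H](C)[C@H](OC(C)(C)O1)[C@@H](C)[C@H]1[C@@H](C)C(=O)O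
F5 | step 17 | 9,13-dihydroxy seco acid (11-O-TBS, 3,5-O-isopropylidene, 8-methylene) | O[C@H](C)[C@H](C)[C@H](O[Si](C)(C)C(C)(C)C)[C@@H](C)C(O)C(=C)C[C@H](C)[C@H](OC(C)(C)O1)[C@@H](C)[C@H]1[C@@H](C)C(=O)O
F6 | step 16 | (2S,3R,4S,5R)-3-[(tert-butyldimethylsilyl)oxy]-2,4-dimethylhexane-1,5-diol | O[C@H](C)[C@H](C)[C@H](O[Si](C)(C)C(C)(C)C)[C@@H](C)CO
F7 | step 16 | (2R,3S,4R,5S)-4-[(tert-butyldimethylsilyl)oxy]-3,5-dimethyl-6-[(triethylsilyl)oxy]hexan-2-ol | O[C@H](C)[C@H](C)[C@H](O[Si](C)(C)C(C)(C)C)[C@@H](C)CO[Si](CC)(CC)CC
F8 | step 16 | ester of 15 with F7 (C9 as CH2OSiEt3) | C=C(Br)C[C@H](C)[C@H](OC(C)(C)O1)[C@@H](C)[C@H]1[C@@H](C)C(=O)O[C@H](C)[C@H](C)[C@H](O[Si](C)(C)C(C)(C)C)[C@@H](C)CO[Si](CC)(CC)CC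
F9 | step 16 | primary alcohol from F8 (C9 as CH2OH) | C=C(Br)C[C@H](C)[C@H](OC(C)(C)O1)[C@@H](C)[C@H]1[C@@H](C)C(=O)O[C@H](C)[C@H](C)[C@H](O[Si](C)(C)C(C)(C)C)[C@@H](C)CO
F10 | step 12 | (2R,3S,4S,5R)-3,5-dihydroxy-2,4-dimethylhexanoic acid | O[C@H](C)[C@H](C)[C@H](O)[C@@H](C)C(=O)O
A1 | alternative 1 | C3–C11 5,9-diol with 4-methoxybenzyl and tert-butyldimethylsilyl end groups | COc1ccc(COC[C@H](C)[C@@H](O)[C@@H](C)C[C@@H](C)[C@@H](O)[C@H](C)CO[Si](C)(C)C(C)(C)C)cc1
A2 | alternative 1 | (E,E)-C3–C11 skipped diene with alkenes at C5=C6 and C8=C9 | COc1ccc(COC[C@H](C)/C=C(\C)C/C(C)=C/[C@H](C)CO[Si](C)(C)C(C)(C)C)cc1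
A3 | alternative 2 | 3-oxo-5-hydroxy 14-membered lactone, 9-O-(4-methoxybenzyl), 11-O-TBS | O=C1[C@H](C)C(=O)[C@H](C)[C@@H](O)[C@@H](C)C[C@@H](C)[C@@H](OCc2ccc(OC)cc2)[C@H](C)[C@@H](O[Si](C)(C)C(C)(C)C)[C@@H](C)[C@@H](C)O1
A4 | alternative 2 | O13 propionate carrying the C3–C5 β-lactone | CCC(=O)O[C@H](C)[C@H](C)[C@H](O[Si](C)(C)C(C)(C)C)[C@@H](C)[C@H](OCc1ccc(OC)cc1)[C@H](C)C[C@H](C)[C@@H]2OC(=O)[C@@H]2C
A5 | alternative 3 | 14-membered lactone with the (E)-C11=C12 alkene | O=C1[C@H](C)[C@@H](O[Si](C)(C)C(C)(C)C)[C@H](C)[C@@H](O[Si](C)(C)C(C)(C)C)[C@@H](C)C[C@@H](C)[C@@H](OCc2ccc(OC)cc2)[C@H](C)/C=C(\C)[C@@H](C)O1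
A6 | alternative 3 | diene ester with C10 vinyl and C12 isopropenyl groups | C=C(C)[C@@H](C)OC(=O)[C@H](C)[C@@H](O[Si](C)(C)C(C)(C)C)[C@H](C)[C@@H](O[Si](C)(C)C(C)(C)C)[C@@H](C)C[C@@H](C)[C@@H](OCc1ccc(OC)cc1)[C@H](C)C=C
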